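**Retrosynthetic overview**

1. Phyltetralin ⇐ double O-methylation of the tetralin diol ⇐ one acid-catalysed cascade that joins veratrole to the open-chain diol acetal ArCH2–CH(CH2OH)–CH(CH2OH)–CH(OMe)2 (Ar = 3,4-dimethoxyphenyl): the C1–C1′ bond to the pendant aryl forms first, then C1–C8a closes the tetralin ring.
2. Enabling feature: C1 is a methine bonded to two veratrole rings through carbons para to a methoxy group (C1′ para to the 4′-OMe, C8a para to the C6-OMe) and lies γ to the oxygen of the C3 CH2O arm; it can therefore enter as an acetal carbon that this oxygen holds in a temporary five-membered ring while two Friedel–Crafts events take place in the required order.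
3. Diol acetal ⇐ LiAlH4 opening of trans-α-(dimethoxymethyl)-β-veratryl-γ-butyrolactone (lactone C=O and OCH2 become the C2 and C3 CH2O arms) ⇐ Mukaiyama-type dimethoxymethylation of (S)-β-veratryl-γ-butyrolactone (sets C2 anti to C3).
4. (S)-Lactone ⇐ asymmetric hydrogenation (sets C3) of the Stobbe half-ester from veratraldehyde and dimethyl succinate.
5. Ring order: γ-lactone (step 3, temporary, opened in step 5); tetrahydrofuran (step 6, temporary, opened again in the same step); tetralin carbocycle (step 6).

Key step: step 6

Assumption: in step 2 the (R,R) antipode of the ligand is taken to deliver the (S) acid; should the sense of induction be the opposite, the (S,S) ligand is used and nothing else changes.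

**Route**

Step 1
Reactants: 1 veratraldehyde (3,4-dimethoxybenzaldehyde); 2 dimethyl succinate
Product: 3 (E)-4-(3,4-dimethoxyphenyl)-3-(methoxycarbonyl)but-3-enoic acid
Conditions: NaOMe, MeOH, reflux; then aq. HCl
Reagents that add atoms: none
Why: Stobbe condensation: the succinate enolate adds to the aldehyde, the alkoxide lactonises onto the distal ester and E1cB opening of the paraconate should give the (E)-arylidene half-ester with the free acid on the CH2 arm, which differentiates the two carboxyl groups for step 3.

Step 2
Reactants: 3 (E)-4-(3,4-dimethoxyphenyl)-3-(methoxycarbonyl)but-3-enoic acid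
Product: 4 (S)-4-(3,4-dimethoxyphenyl)-3-(methoxycarbonyl)butanoic acid
Conditions: H2 (5 bar), [Rh(cod)2]BF4 (1 mol%), (R,R)-MOD-DIOP (1.1 mol%), Et3N (10 mol%), MeOH, 30 °C
Reagents that add atoms: none
Why: Rh-catalysed asymmetric hydrogenation of an arylidenesuccinate (itaconate-type) half-ester, a substrate class in which carboxylate-assisted binding to Rh–bisphosphine catalysts gives strong enantiofacial control; delivery of H2 to one face of the trisubstituted alkene should set the future C3 as (S).

Step 3
Reactants: 4 (S)-4-(3,4-dimethoxyphenyl)-3-(methoxycarbonyl)butanoic acid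
Product: 6 (S)-4-(3,4-dimethoxybenzyl)dihydrofuran-2(3H)-one, via hydroxy acid 5 (not isolated)
Conditions: KOH (1 equiv), EtOH; CaCl2, NaBH4, EtOH, −10 °C to rt; then 2 M HCl, rt
Reagents that add atoms: none
Why: Chemoselective borohydride reduction (Ca(BH4)2 reduces the ester but leaves the carboxylate salt) followed by acid-promoted lactonisation of 5; the stereocentre is not involved and the carbonyl stays on the CH2 arm, so the β-benzyl lactone should result.

Step 4
Reactants: 6 (S)-4-(3,4-dimethoxybenzyl)dihydrofuran-2(3H)-one
Product: 8 (3R,4S)-4-(3,4-dimethoxybenzyl)-3-(dimethoxymethyl)dihydrofuran-2(3H)-one, via silyl ketene acetal 7 (not isolated)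
Conditions: LDA, THF, −78 °C, then TMSCl; solvent exchange; HC(OMe)3, TMSOTf (10 mol%), CH2Cl2, −78 °C
Reagents that add atoms: trimethyl orthoformate, COC(OC)OC
Why: Mukaiyama-type coupling of silyl ketene acetal 7 with the dimethoxycarbenium ion generated from the orthoformate; the electrophile should approach the ring face anti to the C4 benzyl group, which sets the future C2 trans to it as (3R).

Step 5
Reactants: 8 (3R,4S)-4-(3,4-dimethoxybenzyl)-3-(dimethoxymethyl)dihydrofuran-2(3H)-one
Product: 9 (2S,3S)-2-(3,4-dimethoxybenzyl)-3-(dimethoxymethyl)butane-1,4-diol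
Conditions: LiAlH4, THF, 0 °C to rt; aq. NaOH work-up
Reagents that add atoms: none
Why: Hydride reduction of a lactone to the 1,4-diol with LiAlH4; the dimethyl acetal is inert to hydride and to the basic work-up, and neither stereocentre is touched.

Step 6
Reactants: 9 (2S,3S)-2-(3,4-dimethoxybenzyl)-3-(dimethoxymethyl)butane-1,4-diol; 10 veratrole (1,2-dimethoxybenzene)
Product: 13 [(1R,2S,3S)-1-(3,4-dimethoxyphenyl)-6,7-dimethoxy-1,2,3,4-tetrahydronaphthalene-2,3-diyl]dimethanol, via cyclic methyl acetal 11 (not isolated), via 2-aryltetrahydrofuran 12 (not isolated)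
Conditions: veratrole (5 equiv), TfOH (20 mol%), HFIP/CH2Cl2 1:3, 0 °C to rt
Reagents that add atoms: none
Why: Acid ionises the dimethyl acetal of 9 and the hydroxyl of the C3 arm captures the oxocarbenium carbon C1 (5-exo-trig O-cyclisation) to give 11, which ionises again to a cyclic oxocarbenium ion that veratrole attacks through C4 (para to OMe) on the face opposite the cis CH2OH and benzyl groups, forming the C1–C1′ bond of 12. The same acid then cleaves the C1–O bond of 12, now benzylic and para-methoxy-stabilised, and the cation is captured by the tethered veratryl ring at the carbon para to its 3-OMe in a six-membered Friedel–Crafts closure (6-exo at the cationic carbon) that forms C1–C8a. The closest known reaction types are the acid-promoted Friedel–Crafts C-arylation of 2-alkoxytetrahydrofurans (C-aryl glycoside type) and the acid-induced isomerisation of 2-aryl-4-benzyl-3-(hydroxymethyl)tetrahydrofuran lignans to 1-aryltetralins (the lariciresinol to isolariciresinol change). C1 is set in the carbocyclisation, through a chair-like transition state in which the aryl group and the C2 and C3 hydroxymethyl arms are all equatorial, which should give the 1,2-trans (1R) product; C2 and C3 are spectators. The step needs O-capture before C-capture at C1 (secured by the free γ-hydroxyl, a far better nucleophile than the arene, which leaves premature carbocyclisation only a strained bridged closure), para-to-OMe regioselectivity on both arenes, and suppression of bis-arylation and oligomerisation (secured by excess veratrole and the high effective molarity of the ring closure).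

Step 7
Reactants: 13 [(1R,2S,3S)-1-(3,4-dimethoxyphenyl)-6,7-dimethoxy-1,2,3,4-tetrahydronaphthalene-2,3-diyl]dimethanol
Product: 14 phyltetralin, (1R,2S,3S)-1-(3,4-dimethoxyphenyl)-6,7-dimethoxy-2,3-bis(methoxymethyl)-1,2,3,4-tetrahydronaphthalene
Conditions: NaH, MeI, THF/DMF, 0 °C to rt
Reagents that add atoms: iodomethane, CI
Why: Williamson ether synthesis: both primary alkoxides are methylated by MeI, while the aryl methyl ethers and the doubly benzylic C1–H (not acidic enough for NaH) are unaffected, so no stereocentre is at risk.

**Compound list**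

1 | veratraldehyde (3,4-dimethoxybenzaldehyde) | COc1ccc(C=O)cc1OC | starting material
2 | dimethyl succinate | COC(=O)CCC(=O)OC | starting material
3 | (E)-4-(3,4-dimethoxyphenyl)-3-(methoxycarbonyl)but-3-enoic acid | COC(=O)/C(CC(=O)O)=C/c1ccc(OC)c(OC)c1 | intermediate
4 | (S)-4-(3,4-dimethoxyphenyl)-3-(methoxycarbonyl)butanoic acid | COC(=O)[C@@H](Cc1ccc(OC)c(OC)c1)CC(=O)O | intermediate
5 | (S)-4-(3,4-dimethoxyphenyl)-3-(hydroxymethyl)butanoic acid (hydroxy acid, formed as its carboxylate salt) | OC[C@@H](Cc1ccc(OC)c(OC)c1)CC(=O)O | intermediate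
6 | (S)-4-(3,4-dimethoxybenzyl)dihydrofuran-2(3H)-one | O=C1OC[C@@H](Cc2ccc(OC)c(OC)c2)C1 | intermediate
7 | (S)-{[4-(3,4-dimethoxybenzyl)-4,5-dihydrofuran-2-yl]oxy}trimethylsilane (silyl ketene acetal) | C[Si](C)(C)OC1=C[C@H](Cc2ccc(OC)c(OC)c2)CO1 | intermediate
8 | (3R,4S)-4-(3,4-dimethoxybenzyl)-3-(dimethoxymethyl)dihydrofuran-2(3H)-one (trans) | O=C1OC[C@@H](Cc2ccc(OC)c(OC)c2)[C@@H]1C(OC)OC | intermediate
9 | (2S,3S)-2-(3,4-dimethoxybenzyl)-3-(dimethoxymethyl)butane-1,4-diol | OC[C@@H](Cc1ccc(OC)c(OC)c1)[C@@H](CO)C(OC)OC | intermediate
10 | veratrole (1,2-dimethoxybenzene) | COc1ccccc1OC | starting material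
11 | [(3S,4S)-4-(3,4-dimethoxybenzyl)-2-methoxytetrahydrofuran-3-yl]methanol (cyclic methyl acetal, both anomers) | COC1OC[C@@H](Cc2ccc(OC)c(OC)c2)[C@H]1CO | intermediate
12 | [(2R,3S,4S)-4-(3,4-dimethoxybenzyl)-2-(3,4-dimethoxyphenyl)tetrahydrofuran-3-yl]methanol (2,3-trans, 3,4-cis) | OC[C@H]1[C@H](c2ccc(OC)c(OC)c2)OC[C@H]1Cc1ccc(OC)c(OC)c1 | intermediate
13 | [(1R,2S,3S)-1-(3,4-dimethoxyphenyl)-6,7-dimethoxy-1,2,3,4-tetrahydronaphthalene-2,3-diyl]dimethanol (all-trans) | OC[C@H]1Cc2cc(OC)c(OC)cc2[C@@H](c2ccc(OC)c(OC)c2)[C@@H]1CO | intermediate
14 | phyltetralin, (1R,2S,3S)-1-(3,4-dimethoxyphenyl)-6,7-dimethoxy-2,3-bis(methoxymethyl)-1,2,3,4-tetrahydronaphthalene | COC[C@H]1Cc2cc(OC)c(OC)cc2[C@@H](c2ccc(OC)c(OC)c2)[C@@H]1COC | target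

**Summary and risks**

Total step count: 7. Longest linear sequence: 7 steps (from 1).

Steps most likely to fail:

Step 6. The cascade may leave its intended order. Premature attack of the tethered arene on the cyclic oxocarbenium ion would give a bridged ether and later a tetralin-1-yl cation, where loss of the C2 proton and unselective reprotonation could erode the 2,3-trans relationship. Veratrole may also be too slow towards the oxocarbenium ion, leading to oligomerisation through the substrate's own arene. Fallback: the C1–C1′ bond is made by carbonyl addition instead of Friedel–Crafts arylation. Setting out from 9, mild aqueous acid hydrolysis (AcOH/H2O/THF) should give the lactol (3S,4S)-4-(3,4-dimethoxybenzyl)-3-(hydroxymethyl)tetrahydrofuran-2-ol F1. Excess 3,4-dimethoxyphenylmagnesium bromide (THF, 0 °C to rt) should add to its open hydroxy-aldehyde form to give the benzylic triol (2S,3S)-2-(3,4-dimethoxybenzyl)-3-[(3,4-dimethoxyphenyl)(hydroxy)methyl]butane-1,4-diol F2 as a mixture of carbinol epimers. TFA in CH2Cl2 at 0 °C should then ionise the benzylic alcohol and close the tetralin ring by intramolecular Friedel–Crafts alkylation with the same chair-like, all-equatorial control. The route is rejoined at 13.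

Step 4. Facial control in the C–C bond formation may be incomplete, the silyl ketene acetal may be lost by protodesilylation before it couples, or the carbenium ion may attack the electron-rich arene. Fallback: Claisen formylation followed by acetalisation under thermodynamic control. Setting out from 6, LDA then ethyl formate (THF, −78 °C to rt) should give (S)-4-(3,4-dimethoxybenzyl)-3-(hydroxymethylene)dihydrofuran-2(3H)-one F3. Treatment with HC(OMe)3 and MeOH with catalytic p-TsOH should convert the enolised formyl group into the dimethyl acetal; the epimerisable α-centre is expected to settle trans to the benzyl group. The route is rejoined at 8.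

Step 2. Enantiofacial discrimination in the hydrogenation may be insufficient. Fallback: classical resolution in place of asymmetric catalysis. Setting out from 3, hydrogenation over Pd/C (H2, MeOH) should give racemic 4-(3,4-dimethoxyphenyl)-3-(methoxycarbonyl)butanoic acid F4. Crystallisation of the diastereomeric 1-phenylethylammonium salts, made with the amine enantiomer found in a two-run screen to precipitate the (S)-acid, should allow that acid to be collected as 1-phenylethylammonium (S)-4-(3,4-dimethoxyphenyl)-3-(methoxycarbonyl)butanoate F5. Acidification with dilute HCl frees the acid, and the route is rejoined at 4.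

**Further compounds**

F1 | step 6 | (3S,4S)-4-(3,4-dimethoxybenzyl)-3-(hydroxymethyl)tetrahydrofuran-2-ol (both anomers) | OC1OC[C@@H](Cc2ccc(OC)c(OC)c2)[C@H]1CO
F2 | step 6 | (2S,3S)-2-(3,4-dimethoxybenzyl)-3-[(3,4-dimethoxyphenyl)(hydroxy)methyl]butane-1,4-diol (carbinol epimers) | OC[C@@H](Cc1ccc(OC)c(OC)c1)[C@@H](CO)C(O)c1ccc(OC)c(OC)c1
F3 | step 4 | (S)-4-(3,4-dimethoxybenzyl)-3-(hydroxymethylene)dihydrofuran-2(3H)-one | O=C1OC[C@@H](Cc2ccc(OC)c(OC)c2)C1=CO
F4 | step 2 | racemic 4-(3,4-dimethoxyphenyl)-3-(methoxycarbonyl)butanoic acid | COC(=O)C(Cc1ccc(OC)c(OC)c1)CC(=O)O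
F5 | step 2 | 1-phenylethylammonium (S)-4-(3,4-dimethoxyphenyl)-3-(methoxycarbonyl)butanoate (the structure does not show the hand of the amine) | COC(=O)[C@@H](Cc1ccc(OC)c(OC)c1)CC(=O)[O-].CC([NH3+])c1ccccc1
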